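**Retrosynthetic overview**
1. Target ⇐ acetylation of the C6 alcohol and hydroxyl-directed epoxidation of C4=C5 in a (1(10)E,4E)-germacradien-12,8-olide; the oxirane is the last ring.
2. Ten-membered ring ⇐ C6–C7 bond: a 3-(bromomethyl)butenolide is converted into an allylchromium, so the lactone β-carbon (C7, normally an acceptor site) attacks the C6 enal. This one step closes the carbocycle and sets C6, C7 and the exocyclic methylene.
3. Open-chain enal ⇐ C2–C3 bond by a catalytic enantioselective vinylogous aldol addition (sets C2), then acetate formation and amide-to-aldehyde reduction.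
4. Butenolide (first ring) ⇐ esterification with 2-(bromomethyl)acrylic acid and ring-closing metathesis; C8 and the C8–C9 bond ⇐ the same vinylogous aldol addition on cinnamaldehyde.
5. Ring order: butenolide → ten-membered carbocycle → oxirane.

Assumption: atom labels C1–C15 follow germacrane numbering of the target (C12 lactone carbonyl, C13 exocyclic methylene, C8 the lactone-oxygen carbon), and both enantiomers of the bisphosphoramide catalyst are accessible from resolved 1,1'-binaphthyl-2,2'-diamine.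

**Route**

Step 1
Reactants: 1 3-methylbut-2-enoyl chloride; 2 morpholine
Product: 3 4-(3-methylbut-2-enoyl)morpholine
Conditions: aq. NaOH, CH2Cl2, 0 °C
Reagents that add atoms: none
Why: Schotten–Baumann N-acylation of a secondary amine by an acid chloride, with no stereocenter formed.

Step 2
Reactants: 3 4-(3-methylbut-2-enoyl)morpholine
Product: 4 4-[(1Z)-1-(tert-butyldimethylsilyloxy)-3-methylbuta-1,3-dien-1-yl]morpholine
Conditions: KN(SiMe3)2, THF, −78 °C; then TBSCl, −78 °C to rt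
Reagents that add atoms: tert-butyldimethylsilyl chloride, CC(C)(C)[Si](C)(C)Cl
Why: γ-Deprotonation of the unsaturated amide to the extended (Z)-amide enolate and O-silylation give the conjugated N,O-silyl ketene acetal used in both vinylogous Mukaiyama aldol steps, with no stereocenter formed.

Step 3
Reactants: 4 4-[(1Z)-1-(tert-butyldimethylsilyloxy)-3-methylbuta-1,3-dien-1-yl]morpholine; 5 (2E)-3-phenylprop-2-enal
Product: 7 (2E,5S,6E)-5-hydroxy-3-methyl-1-(morpholin-4-yl)-7-phenylhepta-2,6-dien-1-one, via trichlorosilyl ether 6 (not isolated)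
Conditions: SiCl4 (1.1 equiv), (S,S)-N,N'-dimethyl-N,N'-bis(3,5-dimethyl-4-oxido-3,5-dihydro-4H-dinaphtho[2,1-d:1',2'-f][1,3,2]diazaphosphepin-4-yl)pentane-1,5-diamine (2 mol %), CH2Cl2, −78 °C; aq. NaHCO3
Reagents that add atoms: none
Why: Lewis-base-activated SiCl4 vinylogous Mukaiyama aldol addition in which the dienolate attacks through its γ-carbon on the Si face of the catalyst-bound aldehyde (this catalyst is the mirror image of the Re-face-selective (R,R) form), setting C8 as 5S and the (2E)-olefin (later C1=C10), after which 6 is hydrolysed on work-up.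

Step 4
Reactants: 7 (2E,5S,6E)-5-hydroxy-3-methyl-1-(morpholin-4-yl)-7-phenylhepta-2,6-dien-1-one
Product: 9 (2E,5S,6E)-5-hydroxy-3-methyl-7-phenylhepta-2,6-dienal, via zirconium hemiaminal 8 (not isolated)
Conditions: Cp2Zr(H)Cl (2.5 equiv), THF, 25 °C, 20 min; H2O/silica gel
Reagents that add atoms: none
Why: Schwartz-reagent reduction of a tertiary amide stops at the zirconium N,O-hemiaminal 8, which collapses to the enal on hydrolytic work-up without touching the olefins or C8 (the free hydroxyl only consumes one extra equivalent as its zirconium alkoxide).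

Step 5
Reactants: 9 (2E,5S,6E)-5-hydroxy-3-methyl-7-phenylhepta-2,6-dienal; 10 2-(bromomethyl)prop-2-enoic acid
Product: 11 (1E,3S,5E)-5-methyl-7-oxo-1-phenylhepta-1,5-dien-3-yl 2-(bromomethyl)prop-2-enoate
Conditions: N,N'-dicyclohexylcarbodiimide, 4-(dimethylamino)pyridine (5 mol %), CH2Cl2, −20 to 0 °C
Reagents that add atoms: none
Why: Steglich esterification of the secondary allylic alcohol with retention at C8, run cold with little nucleophilic catalyst so the allylic bromide survives.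

Step 6
Reactants: 11 (1E,3S,5E)-5-methyl-7-oxo-1-phenylhepta-1,5-dien-3-yl 2-(bromomethyl)prop-2-enoate
Product: 12 (5S)-3-(bromomethyl)-5-[(2E)-2-methyl-4-oxobut-2-en-1-yl]furan-2(5H)-one
Conditions: second-generation Grubbs catalyst (H2IMes)(PCy3)Cl2Ru=CHPh (5 mol %), toluene, 60 °C
Reagents that add atoms: none
Why: Ring-closing metathesis between the acrylate olefin and the styryl olefin closes the five-membered butenolide and expels styrene, while the trisubstituted enal olefin is inert and C8 is untouched.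

Step 7
Reactants: 12 (5S)-3-(bromomethyl)-5-[(2E)-2-methyl-4-oxobut-2-en-1-yl]furan-2(5H)-one; 4 4-[(1Z)-1-(tert-butyldimethylsilyloxy)-3-methylbuta-1,3-dien-1-yl]morpholine
Product: 14 (2E,5S,6E)-8-[(2S)-4-(bromomethyl)-5-oxo-2,5-dihydrofuran-2-yl]-5-hydroxy-3,7-dimethyl-1-(morpholin-4-yl)octa-2,6-dien-1-one, via trichlorosilyl ether 13 (not isolated)
Conditions: SiCl4 (1.1 equiv), (S,S)-N,N'-dimethyl-N,N'-bis(3,5-dimethyl-4-oxido-3,5-dihydro-4H-dinaphtho[2,1-d:1',2'-f][1,3,2]diazaphosphepin-4-yl)pentane-1,5-diamine (2 mol %), CH2Cl2, −78 °C; aq. NaHCO3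
Reagents that add atoms: none
Why: Second catalyst-controlled vinylogous Mukaiyama aldol addition with γ-attack on the Si face of the enal sets C2 (5S in 14) independently of the remote C8 center and installs the (E)-C4=C5 olefin, and the base-free conditions spare the bromide and the acidic butenolide γ-hydrogen.

Step 8
Reactants: 14 (2E,5S,6E)-8-[(2S)-4-(bromomethyl)-5-oxo-2,5-dihydrofuran-2-yl]-5-hydroxy-3,7-dimethyl-1-(morpholin-4-yl)octa-2,6-dien-1-one
Product: 15 (2E,4S,6E)-1-[(2S)-4-(bromomethyl)-5-oxo-2,5-dihydrofuran-2-yl]-2,6-dimethyl-8-(morpholin-4-yl)-8-oxoocta-2,6-dien-4-yl acetate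
Conditions: Ac2O, Sc(OTf)3 (2 mol %), MeCN, −20 °C
Reagents that add atoms: acetic anhydride, CC(=O)OC(C)=O
Why: Lewis-acid-catalysed acetylation of the secondary allylic alcohol with retention, chosen amine-free because pyridine-type bases would be alkylated by the bromomethyl butenolide.

Step 9
Reactants: 15 (2E,4S,6E)-1-[(2S)-4-(bromomethyl)-5-oxo-2,5-dihydrofuran-2-yl]-2,6-dimethyl-8-(morpholin-4-yl)-8-oxoocta-2,6-dien-4-yl acetate
Product: 17 (2E,4S,6E)-1-[(2S)-4-(bromomethyl)-5-oxo-2,5-dihydrofuran-2-yl]-2,6-dimethyl-8-oxoocta-2,6-dien-4-yl acetate, via zirconium hemiaminal 16 (not isolated)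
Conditions: Cp2Zr(H)Cl (1.5 equiv), THF, 0 to 25 °C, 15 min; H2O/silica gel
Reagents that add atoms: none
Why: Chemoselective Schwartz-reagent reduction of the tertiary amide via hemiaminal 16 leaves the acetate and lactone intact, and the short reaction time is relied on to spare the allylic bromide, with no stereocenter touched.

Step 10
Reactants: 17 (2E,4S,6E)-1-[(2S)-4-(bromomethyl)-5-oxo-2,5-dihydrofuran-2-yl]-2,6-dimethyl-8-oxoocta-2,6-dien-4-yl acetate
Product: 20 (1(10)E,2S,4E,6R,7S,8S)-2-acetoxy-6-hydroxygermacra-1(10),4,11(13)-trien-12,8-olide, via allylchromium dichloride 18 (not isolated), via chromium alkoxide 19 (not isolated)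
Conditions: CrCl2 (8 equiv), 4 Å molecular sieves, THF, 25 °C, slow addition of 17 (final 2 mM); H2O
Reagents that add atoms: none
Why: Intramolecular Nozaki–Hiyama–Kishi allylation in which divalent chromium inserts into the C–Br bond and the γ-carbon C7 of allylchromium 18 adds to the C6 aldehyde through a closed chair transition state on the butenolide face anti to the C8 side chain, which should give the trans-fused lactone (7S), the anti C6/C7 relationship (6R) expected for an (E)-γ-substituted allylmetal, the exocyclic methylene by allylic transposition and the ten-membered ring at high dilution.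

Step 11
Reactants: 20 (1(10)E,2S,4E,6R,7S,8S)-2-acetoxy-6-hydroxygermacra-1(10),4,11(13)-trien-12,8-olide
Product: 21 (1(10)E,2S,4R,5R,6S,7S,8S)-2-acetoxy-4,5-epoxy-6-hydroxygermacra-1(10),11(13)-dien-12,8-olide
Conditions: VO(acac)2 (5 mol %), t-BuOOH, CH2Cl2, 0 °C
Reagents that add atoms: tert-butyl hydroperoxide, CC(C)(C)OO
Why: Hydroxyl-directed vanadium-catalysed epoxidation is selective for the C4=C5 olefin of the allylic alcohol over the acetoxy-flanked C1=C10 and the electron-poor methylene olefin, and oxygen is delivered on the open outer ring face syn to the C6–O bond in the A(1,3)-minimised conformer, giving the threo (4R,5R) trans-epoxide.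

Step 12
Reactants: 21 (1(10)E,2S,4R,5R,6S,7S,8S)-2-acetoxy-4,5-epoxy-6-hydroxygermacra-1(10),11(13)-dien-12,8-olide
Product: 22 (1(10)E,2S,4R,5R,6S,7R,8S)-2,6-diacetoxy-4,5-epoxygermacra-1(10),11(13)-dien-12,8-olide
Conditions: Ac2O, pyridine, 4-(dimethylamino)pyridine (cat.), CH2Cl2, 0 °C
Reagents that add atoms: acetic anhydride, CC(=O)OC(C)=O
Why: Base-catalysed acetylation of the C6 alcohol with retention completes the diacetate, and the basic medium avoids acid-induced transannular opening of the epoxide.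

**Compound list**
1 | 3-methylbut-2-enoyl chloride | CC(C)=CC(=O)Cl | starting material
2 | morpholine | C1COCCN1 | starting material
3 | 4-(3-methylbut-2-enoyl)morpholine | CC(C)=CC(=O)N1CCOCC1 | intermediate
4 | 4-[(1Z)-1-(tert-butyldimethylsilyloxy)-3-methylbuta-1,3-dien-1-yl]morpholine | C=C(C)/C=C(\O[Si](C)(C)C(C)(C)C)N1CCOCC1 | intermediate
5 | (2E)-3-phenylprop-2-enal (cinnamaldehyde) | O=C/C=C/c1ccccc1 | starting material
6 | trichlorosilyl ether of 7 (not isolated) | Cl[Si](Cl)(Cl)O[C@H](/C=C/c1ccccc1)C/C(C)=C/C(=O)N1CCOCC1 | intermediate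
7 | (2E,5S,6E)-5-hydroxy-3-methyl-1-(morpholin-4-yl)-7-phenylhepta-2,6-dien-1-one | O[C@H](/C=C/c1ccccc1)C/C(C)=C/C(=O)N1CCOCC1 | intermediate
8 | zirconium alkoxide/N,O-hemiaminal from 7 and two Cp2ZrCl units (not isolated; cyclopentadienyl rings drawn σ-bonded) | Cl[Zr](C1C=CC=C1)(C1C=CC=C1)O[C@H](/C=C/c1ccccc1)C/C(C)=C/C(O[Zr](Cl)(C1C=CC=C1)C1C=CC=C1)N1CCOCC1 | intermediate
9 | (2E,5S,6E)-5-hydroxy-3-methyl-7-phenylhepta-2,6-dienal | O[C@H](/C=C/c1ccccc1)C/C(C)=C/C=O | intermediate
10 | 2-(bromomethyl)prop-2-enoic acid | C=C(CBr)C(=O)O | starting material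
11 | (1E,3S,5E)-5-methyl-7-oxo-1-phenylhepta-1,5-dien-3-yl 2-(bromomethyl)prop-2-enoate | C=C(CBr)C(=O)O[C@H](/C=C/c1ccccc1)C/C(C)=C/C=O | intermediate
12 | (5S)-3-(bromomethyl)-5-[(2E)-2-methyl-4-oxobut-2-en-1-yl]furan-2(5H)-one | BrCC1=C[C@H](C/C(C)=C/C=O)OC1=O | intermediate
13 | trichlorosilyl ether of 14 (not isolated) | BrCC1=C[C@H](C/C(C)=C/[C@@H](O[Si](Cl)(Cl)Cl)C/C(C)=C/C(=O)N2CCOCC2)OC1=O | intermediate
14 | (2E,5S,6E)-8-[(2S)-4-(bromomethyl)-5-oxo-2,5-dihydrofuran-2-yl]-5-hydroxy-3,7-dimethyl-1-(morpholin-4-yl)octa-2,6-dien-1-one | BrCC1=C[C@H](C/C(C)=C/[C@@H](O)C/C(C)=C/C(=O)N2CCOCC2)OC1=O | intermediate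
15 | (2E,4S,6E)-1-[(2S)-4-(bromomethyl)-5-oxo-2,5-dihydrofuran-2-yl]-2,6-dimethyl-8-(morpholin-4-yl)-8-oxoocta-2,6-dien-4-yl acetate | BrCC1=C[C@H](C/C(C)=C/[C@@H](OC(C)=O)C/C(C)=C/C(=O)N2CCOCC2)OC1=O | intermediate
16 | zirconium N,O-hemiaminal from 15 (not isolated; cyclopentadienyl rings drawn σ-bonded) | BrCC1=C[C@H](C/C(C)=C/[C@@H](OC(C)=O)C/C(C)=C/C(O[Zr](Cl)(C2C=CC=C2)C2C=CC=C2)N2CCOCC2)OC1=O | intermediate
17 | (2E,4S,6E)-1-[(2S)-4-(bromomethyl)-5-oxo-2,5-dihydrofuran-2-yl]-2,6-dimethyl-8-oxoocta-2,6-dien-4-yl acetate | BrCC1=C[C@H](C/C(C)=C/[C@@H](OC(C)=O)C/C(C)=C/C=O)OC1=O | intermediate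
18 | allylchromium dichloride from 17 (not isolated) | Cl[Cr](Cl)CC1=C[C@H](C/C(C)=C/[C@@H](OC(C)=O)C/C(C)=C/C=O)OC1=O | intermediate
19 | dichlorochromium alkoxide of 20 (not isolated) | C=C1C(=O)O[C@H]2C/C(C)=C/[C@@H](OC(C)=O)C/C(C)=C/[C@@H](O[Cr](Cl)Cl)[C@H]12 | intermediate
20 | (1(10)E,2S,4E,6R,7S,8S)-2-acetoxy-6-hydroxygermacra-1(10),4,11(13)-trien-12,8-olide | C=C1C(=O)O[C@H]2C/C(C)=C/[C@@H](OC(C)=O)C/C(C)=C/[C@@H](O)[C@H]12 | intermediate
21 | (1(10)E,2S,4R,5R,6S,7S,8S)-2-acetoxy-4,5-epoxy-6-hydroxygermacra-1(10),11(13)-dien-12,8-olide | C=C1C(=O)O[C@H]2C/C(C)=C/[C@@H](OC(C)=O)C[C@@]3(C)O[C@@H]3[C@@H](O)[C@H]12 | intermediate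
22 | (1(10)E,2S,4R,5R,6S,7R,8S)-2,6-diacetoxy-4,5-epoxygermacra-1(10),11(13)-dien-12,8-olide (CNP0270851.2) | C=C1C(=O)O[C@H]2C/C(C)=C/[C@@H](OC(C)=O)C[C@@]3(C)O[C@@H]3[C@@H](OC(C)=O)[C@H]12 | target

**Totals**
Total step count: 12.
Longest linear sequence: 12 steps (1 → 22; ketene acetal 4 is made once and used in steps 3 and 7).

**Three steps most likely to fail**

Step 10 (macrocyclisation). The risks are oligomerisation, attack through C13 instead of C7, and loss of facial control at C6 in the strained ten-membered transition state. The fallback sets out from 17 and replaces the reductive metalation by a preformed boron nucleophile. Pd2(dba)3-catalysed borylation of the allylic bromide with bis(pinacolato)diboron gives the isolable allylboronate (2E,4S,6E)-2,6-dimethyl-8-oxo-1-{(2S)-5-oxo-4-[(4,4,5,5-tetramethyl-1,3,2-dioxaborolan-2-yl)methyl]-2,5-dihydrofuran-2-yl}octa-2,6-dien-4-yl acetate F1. This 2-(alkoxycarbonyl)allylboronate is too sluggish to react on its own, so it can be purified and then cyclised at high dilution with catalytic Sc(OTf)3 through a closed six-membered allylboration transition state; hydrolysis of the borate returns the route at 20.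

Step 9 (amide reduction next to an allylic bromide, a lactone and an acetate). The fallback sets out from 12 and avoids any amide. 3-Methylbut-2-enal is converted with TBSOTf and Et3N into the aldehyde-level dienol ether tert-butyl(dimethyl){[(1E)-3-methylbuta-1,3-dien-1-yl]oxy}silane F2. A vinylogous Mukaiyama aldol addition of F2 to 12, promoted by the Si-face-directing enantiomer of 4-(1H-indol-3-ylmethyl)-2-phenyl-3-tosyl-1,3,2-oxazaborolidin-5-one, gives directly the hydroxy enal (5S)-3-(bromomethyl)-5-[(2E,4S,6E)-4-hydroxy-2,6-dimethyl-8-oxoocta-2,6-dien-1-yl]furan-2(5H)-one F3. Acetylation under the conditions of step 8 then returns the route at 17.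

Step 11 (face and site selectivity of the epoxidation on a flexible, acid-sensitive germacradiene). The fallback sets out from 17 and fixes the epoxide by reagent control before ring closure. Luche reduction (NaBH4, CeCl3) gives the allylic alcohol (2E,4S,6E)-1-[(2S)-4-(bromomethyl)-5-oxo-2,5-dihydrofuran-2-yl]-8-hydroxy-2,6-dimethylocta-2,6-dien-4-yl acetate F4. Sharpless asymmetric epoxidation with Ti(OiPr)4, D-(−)-diethyl tartrate and t-BuOOH gives the epoxy alcohol (2E,4S)-1-[(2S)-4-(bromomethyl)-5-oxo-2,5-dihydrofuran-2-yl]-5-[(2R,3R)-3-(hydroxymethyl)-2-methyloxiran-2-yl]-2-methylpent-2-en-4-yl acetate F5. Dess–Martin oxidation gives the epoxy aldehyde (2E,4S)-1-[(2S)-4-(bromomethyl)-5-oxo-2,5-dihydrofuran-2-yl]-5-[(2R,3S)-3-formyl-2-methyloxiran-2-yl]-2-methylpent-2-en-4-yl acetate F6. CrCl2-mediated ring closure of F6 under the conditions of step 10 then returns the route at 21.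

Further compounds
F1 | step 10 | (2E,4S,6E)-2,6-dimethyl-8-oxo-1-{(2S)-5-oxo-4-[(4,4,5,5-tetramethyl-1,3,2-dioxaborolan-2-yl)methyl]-2,5-dihydrofuran-2-yl}octa-2,6-dien-4-yl acetate | CC1(C)OB(CC2=C[C@H](C/C(C)=C/[C@@H](OC(C)=O)C/C(C)=C/C=O)OC2=O)OC1(C)C
F2 | step 9 | tert-butyl(dimethyl){[(1E)-3-methylbuta-1,3-dien-1-yl]oxy}silane | C=C(C)/C=C/O[Si](C)(C)C(C)(C)C
F3 | step 9 | (5S)-3-(bromomethyl)-5-[(2E,4S,6E)-4-hydroxy-2,6-dimethyl-8-oxoocta-2,6-dien-1-yl]furan-2(5H)-one | BrCC1=C[C@H](C/C(C)=C/[C@@H](O)C/C(C)=C/C=O)OC1=O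
F4 | step 11 | (2E,4S,6E)-1-[(2S)-4-(bromomethyl)-5-oxo-2,5-dihydrofuran-2-yl]-8-hydroxy-2,6-dimethylocta-2,6-dien-4-yl acetate | BrCC1=C[C@H](C/C(C)=C/[C@@H](OC(C)=O)C/C(C)=C/CO)OC1=O
F5 | step 11 | (2E,4S)-1-[(2S)-4-(bromomethyl)-5-oxo-2,5-dihydrofuran-2-yl]-5-[(2R,3R)-3-(hydroxymethyl)-2-methyloxiran-2-yl]-2-methylpent-2-en-4-yl acetate | BrCC1=C[C@H](C/C(C)=C/[C@@H](OC(C)=O)C[C@@]2(C)O[C@@H]2CO)OC1=O
F6 | step 11 | (2E,4S)-1-[(2S)-4-(bromomethyl)-5-oxo-2,5-dihydrofuran-2-yl]-5-[(2R,3S)-3-formyl-2-methyloxiran-2-yl]-2-methylpent-2-en-4-yl acetate | BrCC1=C[C@H](C/C(C)=C/[C@@H](OC(C)=O)C[C@@]2(C)O[C@@H]2C=O)OC1=O
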